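**Strategy.** Ring A is a pentasubstituted benzene whose oxygens sit on the alternating carbons C5, C7 and C8a. It therefore divides into three oxygenated alkynes: C4a≡C5(OMe), C6(H)≡C7(OSi) and C8(prenyl)≡C8a(O1). The first and last are already linked by the O1–C2–C3–C4 chain of ring C. One rhodium-catalysed [2+2+2] cycloaddition of this enantiopure 1,7-diyne, a methoxy ynone tethered to a secondary benzylic ynol ether, with triisopropylsiloxyacetylene forms C4a–C8a, C5–C6 and C7–C8. It closes rings A and C together and fixes the prenyl group at C8. C2 is set earlier by asymmetric ketone reduction. Demethylation at O5 and desilylation at O7 finish the synthesis.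

Key step: step 11

**Remarks on the chemistry**
- Flavanone numbering (O1, C2, C3, C4, C4a, C5–C8, C8a) is also used for the open-chain precursors.
- C6 carries hydrogen, so the third alkyne must be terminal.
- Assumption: every intermediate that carries the benzylic ynol ether is kept at or below 25 °C and away from acid, because retro-ene, [3,3] and hydration pathways open on heating or protonation.
- The enantiomeric purity should be checked by chiral HPLC after steps 1, 12 and 13.

**Step 1**
Reactants: 1 ethyl 3-(4-methoxyphenyl)-3-oxopropanoate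
Product: 2 ethyl (S)-3-hydroxy-3-(4-methoxyphenyl)propanoate
Conditions: RuCl(p-cymene)[(S,S)-TsDPEN] (1 mol %), HCO2H/Et3N (5:2), 30 °C
Reagents that add atoms: none
Why: Noyori asymmetric transfer hydrogenation of an aryl ketone: in the six-membered hydride/proton transfer state the anisyl ring lies next to the η6-cymene ligand (CH/π contact), so the (S,S)-catalyst delivers hydride to the face that gives the (S)-carbinol, and the mild formate medium spares the solvolysis-prone 4-methoxybenzylic alcohol.

**Step 2**
Reactants: 2 ethyl (S)-3-hydroxy-3-(4-methoxyphenyl)propanoate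
Product: 3 (S)-1-(4-methoxyphenyl)propane-1,3-diol
Conditions: LiAlH4, THF, 0 °C; aqueous NaOH work-up
Reagents that add atoms: none
Why: Hydride reduction of the ester to the primary alcohol, in which no bond to the carbinol stereocentre is touched.

**Step 3**
Reactants: 3 (S)-1-(4-methoxyphenyl)propane-1,3-diol
Product: 4 (S)-1-(4-methoxyphenyl)-3-(triisopropylsilyloxy)propan-1-ol
Conditions: TIPSCl (1.05 equiv), imidazole, CH2Cl2, 0 °C to rt
Reagents that add atoms: triisopropylsilyl chloride, CC(C)[Si](Cl)(C(C)C)C(C)C
Why: Sterically controlled silylation of the primary over the secondary benzylic hydroxyl; the triisopropylsilyl group is chosen because it resists 1,5 O-to-O migration onto the potassium alkoxide of step 4 and later leaves with fluoride, a reagent that an acid-labile ynol ether tolerates.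

**Step 4**
Reactants: 4 (S)-1-(4-methoxyphenyl)-3-(triisopropylsilyloxy)propan-1-ol; 5 trichloroethylene
Product: 7 (S)-{3-[(E)-1,2-dichlorovinyloxy]-3-(4-methoxyphenyl)propoxy}triisopropylsilane, via dichloroacetylene 6 (not isolated)
Conditions: KH (2.2 equiv), THF, 0 °C; 5 (1.1 equiv), −50 °C to rt; water quench
Reagents that add atoms: none
Why: Trichloroethylene route to 1,2-dichlorovinyl ethers: KH dehydrochlorinates 5 to 6, the potassium alkoxide of 4 adds to it in anti fashion and protonation gives the (E)-ether, a sequence established for secondary benzylic alcohols that leaves the C–O bond at the stereocentre intact.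

**Step 5**
Reactants: 7 (S)-{3-[(E)-1,2-dichlorovinyloxy]-3-(4-methoxyphenyl)propoxy}triisopropylsilane; 8 prenyl bromide (1-bromo-3-methylbut-2-ene)
Product: 10 (S)-triisopropyl{3-(4-methoxyphenyl)-3-[(5-methylhex-4-en-1-yn-1-yl)oxy]propoxy}silane, via lithium alkynyl ether 9 (not isolated)
Conditions: nBuLi (2.3 equiv), THF, −78 to −30 °C; then 8 (1.5 equiv), DMPU, −78 °C to rt
Reagents that add atoms: none
Why: Base-induced loss of HCl followed by chlorine–lithium exchange converts the dichlorovinyl ether into lithium acetylide 9, which is alkylated in SN2 fashion at the primary carbon of the allylic bromide (acetylide alkylation in a dipolar cosolvent), so the future C8 substituent is placed unambiguously.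

**Step 6**
Reactants: 10 (S)-triisopropyl{3-(4-methoxyphenyl)-3-[(5-methylhex-4-en-1-yn-1-yl)oxy]propoxy}silane
Product: 11 (S)-3-(4-methoxyphenyl)-3-[(5-methylhex-4-en-1-yn-1-yl)oxy]propan-1-ol
Conditions: TBAF (1.2 equiv), THF, 0 °C to rt
Reagents that add atoms: none
Why: Fluoride-induced cleavage of the primary silyl ether under basic, non-acidic conditions, to which the ynol ether, the skipped enyne and the stereocentre are inert.

**Step 7**
Reactants: 11 (S)-3-(4-methoxyphenyl)-3-[(5-methylhex-4-en-1-yn-1-yl)oxy]propan-1-ol
Product: 12 (S)-3-(4-methoxyphenyl)-3-[(5-methylhex-4-en-1-yn-1-yl)oxy]propanal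
Conditions: nPr4N[RuO4] (5 mol %), NMO (1.5 equiv), 4 Å sieves, CH2Cl2, 0 °C to rt; used at once
Reagents that add atoms: none
Why: Ley–Griffith oxidation stops at the aldehyde and runs without acid or strong base, so neither hydration of the ynol ether nor β-elimination of the alkynyloxy group should intervene.

**Step 8**
Reactants: 12 (S)-3-(4-methoxyphenyl)-3-[(5-methylhex-4-en-1-yn-1-yl)oxy]propanal; 13 chloroacetaldehyde dimethyl acetal
Product: 15 (5S)-1-methoxy-5-(4-methoxyphenyl)-5-[(5-methylhex-4-en-1-yn-1-yl)oxy]pent-1-yn-3-ol (both C3 epimers), via lithium methoxyacetylide 14 (not isolated)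
Conditions: Et2NH, nBuLi (4.5 equiv each), THF, 0 °C; 13 (1.5 equiv), −78 to 0 °C; then 12, −78 °C; pH 7 buffer
Reagents that add atoms: none
Why: Threefold action of Et2NLi on 13 (two eliminations and one deprotonation) gives lithium alkoxyacetylide 14, whose 1,2-addition to the aldehyde at −78 °C outruns enolisation; the new carbinol centre forms without control and is erased in step 9.

**Step 9**
Reactants: 15 (5S)-1-methoxy-5-(4-methoxyphenyl)-5-[(5-methylhex-4-en-1-yn-1-yl)oxy]pent-1-yn-3-ol
Product: 16 (S)-1-methoxy-5-(4-methoxyphenyl)-5-[(5-methylhex-4-en-1-yn-1-yl)oxy]pent-1-yn-3-one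
Conditions: activated MnO2 (15 equiv), CH2Cl2, 0 °C to rt; filtration through Celite, cold concentration, used at once
Reagents that add atoms: none
Why: Heterogeneous MnO2 oxidation of a propargylic alcohol to the ynone under neutral conditions, with removal of the reagent by filtration so that the base- and heat-sensitive β-alkynyloxy ketone needs no chromatography.

**Step 10**
Reactants: 17 acetylene
Product: 20 triisopropylsiloxyacetylene [(ethynyloxy)triisopropylsilane], via lithium acetylide 18 (not isolated), via lithium ethynolate 19 (not isolated)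
Conditions: 17 (excess), nBuLi, THF, −78 °C; LiOOtBu (from tBuOOH, LiN(SiMe3)2, THF, −78 °C), −78 to −10 °C; TIPSOTf, −78 to 0 °C
Reagents that add atoms: tert-butyl hydroperoxide, CC(C)(C)OO; triisopropylsilyl triflate, CC(C)[Si](OS(=O)(=O)C(F)(F)F)(C(C)C)C(C)C
Why: Oxenoid oxidation of a lithium acetylide: the acetylide carbon attacks the peroxide oxygen of LiOOtBu with loss of LiOtBu to give ynolate 19, and the hard, bulky silyl triflate traps it on oxygen (O-silylation of an ynolate), the usual outcome for the triisopropylsilyl group.

**Step 11**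
Reactants: 16 (S)-1-methoxy-5-(4-methoxyphenyl)-5-[(5-methylhex-4-en-1-yn-1-yl)oxy]pent-1-yn-3-one; 20 triisopropylsiloxyacetylene
Product: 21 (S)-5-methoxy-2-(4-methoxyphenyl)-8-(3-methylbut-2-en-1-yl)-7-(triisopropylsilyloxy)chroman-4-one
Conditions: [Rh(cod)2]BF4 (10 mol %), BIPHEP [2,2'-bis(diphenylphosphino)biphenyl] (10 mol %), H2 then Ar (pre-activation), 2,6-di-tert-butyl-4-methylpyridine (20 mol %), CH2Cl2; 20 (3 equiv); 16 added over 2 h, 0 °C to rt
Reagents that add atoms: none
Why: Proposed new method: the cationic monovalent rhodium centre should bind both alkynes of 16 and couple them oxidatively, which forms C4a–C8a and closes ring C as a six-membered ring fused to a trivalent rhodacyclopentadiene whose Rh–C bonds end at C5 and C8; 20 then inserts into the Rh–C5 bond (C5–C6), and reductive elimination from the seven-membered rhodacycle forms C7–C8 and closes ring A as a six-membered carbocycle that is aromatic on release. The closest known reactions are cationic rhodium/bisphosphine [2+2+2] cycloadditions of tethered diynes (aryl alkynyl ether-linked ones included) with monoalkynes and the thermal benzannulations of siloxyalkynes with vinylketenes, whereas a diyne with two oxygenated termini, one of them a secondary alkyl ynol ether, has not been combined with a siloxyalkyne. No stereocentre is created, and C2 lies in the tether with no bond to it made or broken, so it keeps its (S) configuration, and an achiral ligand avoids matched and mismatched pairs. The step needs one orientation of 20, and both new intermolecular bonds are polarity-matched in that orientation: the nucleophilic CH terminus (C6) meets C5, the carbon made electrophilic by conjugation with the C4 carbonyl, while the cation-stabilising oxygenated carbon (C7) meets C8, the nucleophilic β-carbon of the O1 enol ether unit, and a terminal alkyne normally forms its first C–C bond at the unsubstituted carbon anyway. Cross- over homo-cycloaddition is favoured by slow addition of 16 to excess 20, the hindered pyridine scavenges adventitious acid without binding rhodium, and working at or below 25 °C protects the benzylic ynol ether from retro-ene, [3,3] and ionisation pathways.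

**Step 12**
Reactants: 21 (S)-5-methoxy-2-(4-methoxyphenyl)-8-(3-methylbut-2-en-1-yl)-7-(triisopropylsilyloxy)chroman-4-one
Product: 22 (S)-5-hydroxy-2-(4-methoxyphenyl)-8-(3-methylbut-2-en-1-yl)-7-(triisopropylsilyloxy)chroman-4-one
Conditions: MgI2·OEt2 (3 equiv), THF, 50 °C; aqueous Na2S2O3 work-up
Reagents that add atoms: none
Why: Chelation-directed ether cleavage, a method established for 5-O-methyl-8-prenylflavanones: magnesium binds between the C4 carbonyl and O5, iodide removes that methyl group by SN2, the unchelated 4'-methyl ether stays, and the silyl ether kept on O7 stops the prenyl group from cyclising onto a free phenol.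

**Step 13**
Reactants: 22 (S)-5-hydroxy-2-(4-methoxyphenyl)-8-(3-methylbut-2-en-1-yl)-7-(triisopropylsilyloxy)chroman-4-one
Product: 23 (S)-5,7-dihydroxy-2-(4-methoxyphenyl)-8-(3-methylbut-2-en-1-yl)chroman-4-one (target)
Conditions: TBAF/AcOH (1:1, 1.2 equiv), THF, 0 °C
Reagents that add atoms: none
Why: Fluoride cleavage of the aryl silyl ether buffered with acetic acid, so that no free phenoxide or enolate builds up and ring C cannot open to the chalcone, which protects the C2 configuration.

**Compound list**

1 | ethyl 3-(4-methoxyphenyl)-3-oxopropanoate | CCOC(=O)CC(=O)c1ccc(OC)cc1 | starting material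
2 | ethyl (S)-3-hydroxy-3-(4-methoxyphenyl)propanoate | CCOC(=O)C[C@H](O)c1ccc(OC)cc1 | intermediate
3 | (S)-1-(4-methoxyphenyl)propane-1,3-diol | OCC[C@H](O)c1ccc(OC)cc1 | intermediate
4 | (S)-1-(4-methoxyphenyl)-3-(triisopropylsilyloxy)propan-1-ol | CC(C)[Si](OCC[C@H](O)c1ccc(OC)cc1)(C(C)C)C(C)C | intermediate
5 | trichloroethylene | ClC=C(Cl)Cl | starting material
6 | dichloroacetylene (not isolated) | ClC#CCl | intermediate
7 | (S)-{3-[(E)-1,2-dichlorovinyloxy]-3-(4-methoxyphenyl)propoxy}triisopropylsilane | CC(C)[Si](OCC[C@H](O/C(Cl)=C\Cl)c1ccc(OC)cc1)(C(C)C)C(C)C | intermediate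
8 | prenyl bromide | CC(C)=CCBr | starting material
9 | lithium alkynyl ether of 4 (not isolated) | CC(C)[Si](OCC[C@H](OC#C[Li])c1ccc(OC)cc1)(C(C)C)C(C)C | intermediate
10 | (S)-triisopropyl{3-(4-methoxyphenyl)-3-[(5-methylhex-4-en-1-yn-1-yl)oxy]propoxy}silane | CC(C)[Si](OCC[C@H](OC#CCC=C(C)C)c1ccc(OC)cc1)(C(C)C)C(C)C | intermediate
11 | (S)-3-(4-methoxyphenyl)-3-[(5-methylhex-4-en-1-yn-1-yl)oxy]propan-1-ol | OCC[C@H](OC#CCC=C(C)C)c1ccc(OC)cc1 | intermediate
12 | (S)-3-(4-methoxyphenyl)-3-[(5-methylhex-4-en-1-yn-1-yl)oxy]propanal | O=CC[C@H](OC#CCC=C(C)C)c1ccc(OC)cc1 | intermediate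
13 | chloroacetaldehyde dimethyl acetal | COC(CCl)OC | starting material
14 | lithium methoxyacetylide (not isolated) | COC#C[Li] | intermediate
15 | (5S)-1-methoxy-5-(4-methoxyphenyl)-5-[(5-methylhex-4-en-1-yn-1-yl)oxy]pent-1-yn-3-ol, C3 epimers | COC#CC(O)C[C@H](OC#CCC=C(C)C)c1ccc(OC)cc1 | intermediate
16 | (S)-1-methoxy-5-(4-methoxyphenyl)-5-[(5-methylhex-4-en-1-yn-1-yl)oxy]pent-1-yn-3-one | COC#CC(=O)C[C@H](OC#CCC=C(C)C)c1ccc(OC)cc1 | intermediate
17 | acetylene | C#C | starting material
18 | lithium acetylide (not isolated) | [Li]C#C | intermediate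
19 | lithium ethynolate (not isolated) | C#CO[Li] | intermediate
20 | triisopropylsiloxyacetylene | C#CO[Si](C(C)C)(C(C)C)C(C)C | intermediate
21 | (S)-5-methoxy-2-(4-methoxyphenyl)-8-(3-methylbut-2-en-1-yl)-7-(triisopropylsilyloxy)chroman-4-one | COc1ccc([C@@H]2CC(=O)c3c(OC)cc(O[Si](C(C)C)(C(C)C)C(C)C)c(CC=C(C)C)c3O2)cc1 | intermediate
22 | (S)-5-hydroxy-2-(4-methoxyphenyl)-8-(3-methylbut-2-en-1-yl)-7-(triisopropylsilyloxy)chroman-4-one | COc1ccc([C@@H]2CC(=O)c3c(O)cc(O[Si](C(C)C)(C(C)C)C(C)C)c(CC=C(C)C)c3O2)cc1 | intermediate
23 | (S)-5,7-dihydroxy-2-(4-methoxyphenyl)-8-(3-methylbut-2-en-1-yl)chroman-4-one | COc1ccc([C@@H]2CC(=O)c3c(O)cc(O)c(CC=C(C)C)c3O2)cc1 | target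

**Total step count:** 13.
**Longest linear sequence:** 12 (steps 1–9 and 11–13).

**The three steps most likely to fail**

**Step 11.**
- What may go wrong:
  - self-oligomerisation or decay of the siloxyalkyne on the cationic metal;
  - sluggish oxidative coupling of a 1,7-diyne with two donor-substituted termini;
  - insertion in the opposite sense;
  - Lewis-acid ionisation of the C2–O1 bond.
- The fallback uses known chemistry. It takes ring A from phloroglucinol and sets C2 by conjugate addition. It sets out from prenyl bromide 8 and comes back at 21.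
- C-alkylation of commercial 2,4,6-trihydroxyacetophenone with 8 (aqueous KOH) should give 2,4,6-trihydroxy-3-prenylacetophenone F1.
- Silylation of the most acidic, para hydroxyl (TIPSCl, imidazole) should give 2,6-dihydroxy-3-prenyl-4-(triisopropylsilyloxy)acetophenone F2.
- Monomethylation of the less hindered ortho hydroxyl (Me2SO4, K2CO3, acetone) should give 2-hydroxy-6-methoxy-3-prenyl-4-(triisopropylsilyloxy)acetophenone F3.
- Condensation with DMF dimethyl acetal should give the dimethylamino enaminone F4.
- F4 should close with acetic acid to 5-methoxy-8-prenyl-7-(triisopropylsilyloxy)chromone F5.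
- A Hayashi–Miyaura asymmetric 1,4-addition of 4-methoxyphenylboronic acid then delivers 21. Conditions: [Rh(OH)(cod)]2, an electron-poor atropisomeric bisphosphine of the hand that leads to the 2S series, toluene/water, rt.

**Step 9.**
- What may go wrong: once C4 is a ketone, the C3 hydrogens become acidic. The alkynyloxy group may then leave by β-elimination or retro-ene fragmentation during oxidation, filtration or concentration.
- The fallback postpones the oxidation until ring C exists. It sets out from 15 and comes back at 21.
- Carbinol 15 is submitted directly to the conditions of step 11 with 20, since cationic rhodium catalysts of this type accept free propargylic alcohols.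
- This should give (2S)-5-methoxy-2-(4-methoxyphenyl)-8-prenyl-7-(triisopropylsilyloxy)chroman-4-ol F6 as C4 epimers.
- Benzylic oxidation of F6 with MnO2 leads to 21.
- The price is that C5 loses its carbonyl polarisation, so the orientation of 20 would rest on the enol-ether polarity at C8 and on sterics alone.

**Step 10.**
- What may go wrong:
  - disproportionation of LiC≡CH before it is oxidised;
  - silylation of the unhindered parent ynolate on carbon, which would lead to the silylketene.
- The fallback blocks the carbon terminus. It sets out from acetylene 17 and comes back at 20.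
- Monosilylation (nBuLi, Me3SiCl) gives ethynyltrimethylsilane F7, which is also sold.
- Its stable lithium acetylide undergoes the same peroxide oxidation. The hindered ynolate can then be silylated only on oxygen, giving 1-(triisopropylsiloxy)-2-(trimethylsilyl)acetylene F8.
- One equivalent of buffered fluoride (TBAF/AcOH, THF, −78 °C) should remove the small C-bound silyl group faster than the hindered O-bound one and return 20.

**Further compounds**

F1 | step 11 | 2,4,6-trihydroxy-3-prenylacetophenone | CC(=O)c1c(O)cc(O)c(CC=C(C)C)c1O
F2 | step 11 | 2,6-dihydroxy-3-prenyl-4-(triisopropylsilyloxy)acetophenone | CC(=O)c1c(O)cc(O[Si](C(C)C)(C(C)C)C(C)C)c(CC=C(C)C)c1O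
F3 | step 11 | 2-hydroxy-6-methoxy-3-prenyl-4-(triisopropylsilyloxy)acetophenone | CC(=O)c1c(OC)cc(O[Si](C(C)C)(C(C)C)C(C)C)c(CC=C(C)C)c1O
F4 | step 11 | (E)-3-(dimethylamino)-1-[2-hydroxy-6-methoxy-3-prenyl-4-(triisopropylsilyloxy)phenyl]prop-2-en-1-one | CN(C)/C=C/C(=O)c1c(OC)cc(O[Si](C(C)C)(C(C)C)C(C)C)c(CC=C(C)C)c1O
F5 | step 11 | 5-methoxy-8-prenyl-7-(triisopropylsilyloxy)chromen-4-one | COc1cc(O[Si](C(C)C)(C(C)C)C(C)C)c(CC=C(C)C)c2occc(=O)c12
F6 | step 9 | (2S)-5-methoxy-2-(4-methoxyphenyl)-8-prenyl-7-(triisopropylsilyloxy)chroman-4-ol, C4 epimers | COc1ccc([C@@H]2CC(O)c3c(OC)cc(O[Si](C(C)C)(C(C)C)C(C)C)c(CC=C(C)C)c3O2)cc1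
F7 | step 10 | ethynyltrimethylsilane | C#C[Si](C)(C)C
F8 | step 10 | 1-(triisopropylsiloxy)-2-(trimethylsilyl)acetylene | C[Si](C)(C)C#CO[Si](C(C)C)(C(C)C)C(C)C
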